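**Retrosynthetic overview**
1. A ring = acetosyringone 1. The 6-OMe/7-OH/8-OMe array is bought; only the two C–H bonds ortho to the acetyl group must become C–O bonds (O1–C8a and C5–OH).
2. B ring and C2 = methyl 3,4-dihydroxy-5-methoxybenzoate 2, carried as its bis-MOM ether 3.
3. C2–C3 disconnection: crossed Claisen condensation of 1 with 3 gives 1,3-diketone 4, unmasked in the same flask to triphenol diketone 5.
4. Key disconnections, all C–O: C8a–O, O1–C2 and C5–O are made in one flask from 5 (via 6, 7, 8, 9) by directed double aryl C–H oxygenation with cyclodehydration, giving flavone 10.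
5. Ring order: A and B rings are bought; the pyranone C ring is the only ring built and is closed in the last step.

Assumption: the target is a planar, achiral flavone with no stereocentre, so there is no enantiomer to select and the SMILES is taken as the full definition of the structure.

**Step 1**
Reactants: 2 methyl 3,4-dihydroxy-5-methoxybenzoate
Product: 3 methyl 3-methoxy-4,5-bis(methoxymethoxy)benzoate
Conditions: MOMCl (3 equiv), i-Pr2NEt (4 equiv), CH2Cl2, 0 °C → rt
Reagents that add atoms: chloromethyl methyl ether (MOMCl), COCCl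
Why: Both catechol hydroxyls are O-alkylated by the oxocarbenium-type electrophile (MOM ether formation, Williamson-type), giving a base-stable, acid-labile mask that leaves the ester free for the Claisen step.

**Step 2**
Reactants: 1 acetosyringone (1-(4-hydroxy-3,5-dimethoxyphenyl)ethan-1-one); 3 methyl 3-methoxy-4,5-bis(methoxymethoxy)benzoate
Product: 5 1-(3,4-dihydroxy-5-methoxyphenyl)-3-(4-hydroxy-3,5-dimethoxyphenyl)propane-1,3-dione, via bis-MOM diketone 4 (not isolated)
Conditions: 1, LiHMDS (4 equiv), THF, −78 → 0 °C; add 3, 0 → 50 °C; then 3 M HCl/MeOH, 50 °C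
Reagents that add atoms: none
Why: The phenoxide/enolate dianion of 1 is C-acylated by the ester in a crossed Claisen condensation driven by deprotonation of the diketone (the hindered phenoxide O-acylates only reversibly), and acidic methanol then cleaves both MOM acetals without touching the diketone.

**Step 3**
Reactants: 5 1-(3,4-dihydroxy-5-methoxyphenyl)-3-(4-hydroxy-3,5-dimethoxyphenyl)propane-1,3-dione
Product: 10 target flavone (5,7,3',4'-tetrahydroxy-6,8,5'-trimethoxyflavone), via tris-trifluoroacetate diketone 6 (not isolated), via ortho-trifluoroacetoxylated diketone 7 (not isolated), via 5-deoxyflavone tris-trifluoroacetate 8 (not isolated), via flavone tetrakis-trifluoroacetate 9 (not isolated)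
Conditions: TFAA/TFA (1:3), rt, 30 min; then [RuCl2(p-cymene)]2 (5 mol %), K2S2O8 (2.4 equiv), 80 °C; then H2O/THF, rt
Reagents that add atoms: trifluoroacetic acid, OC(=O)C(F)(F)F (both new O atoms of 10); trifluoroacetic anhydride, O=C(OC(=O)C(F)(F)F)C(F)(F)F (CF3CO groups of 6–9 only)
Why: Proposed new method: a Ru(II)-catalysed, ring-selective double aryl C–H oxygenation/cyclodehydration cascade that turns a non-hydroxylated 1,3-diaryl-1,3-diketone directly into a 5-hydroxyflavone. TFAA first masks the three phenols as electron-poor aryl trifluoroacetates (6); the A-ring carbonyl then directs carboxylate-assisted ruthenation of an A-ring C–H (ortho/para to two OMe groups, so far more electron-rich than either B-ring C–H, whose ring carries two acyloxy groups; the two A-ring sites are equivalent by symmetry); persulfate oxidises the ruthenacycle and C–O reductive elimination with trifluoroacetate gives 7; the unmasked ortho oxygen attacks the distal carbonyl and dehydrates in the acidic medium (Baker–Venkataraman-type ring closure) to chromone 8, whose in-plane C4=O directs the second oxygenation at C5 (9); water finally strips the four labile trifluoroacetates. The closest known reactions are Ru/Pd-catalysed ketone-directed ortho C–H hydroxylation of aryl ketones in TFA/TFAA and Ru-catalysed C5–H hydroxylation of flavones, neither shown twice on one ring, on a 1,3-diketone, or coupled to chromone ring closure. K2S2O8 replaces PhI(OCOCF3)2 because iodine(III) would oxidise the diketone CH2.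

**Compound list**
1 | acetosyringone, 1-(4-hydroxy-3,5-dimethoxyphenyl)ethan-1-one (achiral) | CC(=O)c1cc(OC)c(O)c(OC)c1 | starting material
2 | methyl 3,4-dihydroxy-5-methoxybenzoate (methyl 3-O-methylgallate, achiral) | COC(=O)c1cc(O)c(O)c(OC)c1 | starting material
3 | methyl 3-methoxy-4,5-bis(methoxymethoxy)benzoate | COCOc1cc(cc(OC)c1OCOC)C(=O)OC | intermediate
4 | 1-(4-hydroxy-3,5-dimethoxyphenyl)-3-[3-methoxy-4,5-bis(methoxymethoxy)phenyl]propane-1,3-dione (formed as its lithium salt, drawn as the diketo form) | COCOc1cc(cc(OC)c1OCOC)C(=O)CC(=O)c1cc(OC)c(O)c(OC)c1 | intermediate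
5 | 1-(3,4-dihydroxy-5-methoxyphenyl)-3-(4-hydroxy-3,5-dimethoxyphenyl)propane-1,3-dione (drawn as the diketo form, largely the chelated enol) | COc1cc(cc(O)c1O)C(=O)CC(=O)c1cc(OC)c(O)c(OC)c1 | intermediate
6 | tris(trifluoroacetate) of 5: 1-[3-methoxy-4,5-bis(trifluoroacetoxy)phenyl]-3-[3,5-dimethoxy-4-(trifluoroacetoxy)phenyl]propane-1,3-dione | COc1cc(cc(OC(=O)C(F)(F)F)c1OC(=O)C(F)(F)F)C(=O)CC(=O)c1cc(OC)c(OC(=O)C(F)(F)F)c(OC)c1 | intermediate
7 | 1-[3-methoxy-4,5-bis(trifluoroacetoxy)phenyl]-3-[3,5-dimethoxy-2,4-bis(trifluoroacetoxy)phenyl]propane-1,3-dione | COc1cc(cc(OC(=O)C(F)(F)F)c1OC(=O)C(F)(F)F)C(=O)CC(=O)c1cc(OC)c(OC(=O)C(F)(F)F)c(OC)c1OC(=O)C(F)(F)F | intermediate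
8 | 6,8-dimethoxy-2-[3-methoxy-4,5-bis(trifluoroacetoxy)phenyl]-4-oxo-4H-chromen-7-yl trifluoroacetate | COc1cc(cc(OC(=O)C(F)(F)F)c1OC(=O)C(F)(F)F)-c1cc(=O)c2cc(OC)c(OC(=O)C(F)(F)F)c(OC)c2o1 | intermediate
9 | 6,8-dimethoxy-2-[3-methoxy-4,5-bis(trifluoroacetoxy)phenyl]-4-oxo-4H-chromene-5,7-diyl bis(trifluoroacetate) | COc1cc(cc(OC(=O)C(F)(F)F)c1OC(=O)C(F)(F)F)-c1cc(=O)c2c(OC(=O)C(F)(F)F)c(OC)c(OC(=O)C(F)(F)F)c(OC)c2o1 | intermediate
10 | 5,7,3',4'-tetrahydroxy-6,8,5'-trimethoxyflavone, 2-(3,4-dihydroxy-5-methoxyphenyl)-5,7-dihydroxy-6,8-dimethoxy-4H-chromen-4-one (achiral) | COc1cc(-c2cc(=O)c3c(O)c(OC)c(O)c(OC)c3o2)cc(O)c1O | target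

**Totals**
Total step count: 3. Longest linear sequence: 3 steps (2 → 3 → 5 → 10).

**Steps most likely to fail**

Step 3 (the proposed cascade). Risks: the first oxygenation may occur on the B ring and give the ring-swapped flavone, the diketone CH2 may be oxidised, or the reaction may stall at the 5-deoxyflavone. The fallback uses only known chemistry and replaces C–H oxygenation by halogenation and Ullmann-type C–O coupling; it sets out from 1 (and uses 3) and comes back at 10. Dibrominate 1 (NBS 2.1 equiv, MeCN, 0 °C → rt) to 1-(2,6-dibromo-4-hydroxy-3,5-dimethoxyphenyl)ethan-1-one F1. Condense F1 with 3 (LiHMDS, THF; aqueous NH4Cl work-up so the MOM groups stay) to 1-(2,6-dibromo-4-hydroxy-3,5-dimethoxyphenyl)-3-[3-methoxy-4,5-bis(methoxymethoxy)phenyl]propane-1,3-dione F2. Close the pyranone by copper-catalysed intramolecular O-arylation of the enolate (CuI 10 mol %, K2CO3, DMF, 100 °C) to 5-bromo-7-hydroxy-6,8-dimethoxy-2-[3-methoxy-4,5-bis(methoxymethoxy)phenyl]-4H-chromen-4-one F3. Replace the remaining peri bromide by copper-catalysed hydroxylation (CuI, oxalamide ligand, LiOH, DMSO/H2O, 80 °C) to 5,7-dihydroxy-6,8-dimethoxy-2-[3-methoxy-4,5-bis(methoxymethoxy)phenyl]-4H-chromen-4-one F4. Remove the MOM groups (3 M HCl/MeOH, 50 °C) to reach 10.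

Step 2 (Claisen condensation of the unprotected dianion with one-flask unmasking). Risks: the dianion may be sluggish toward the electron-rich ester, and the acid stage may be incomplete. The fallback replaces acyl substitution by aldol addition and oxidation on fully protected partners; it sets out from 1 and 3 and comes back at 5. Protect 1 (MOMCl, i-Pr2NEt, CH2Cl2) as 1-[3,5-dimethoxy-4-(methoxymethoxy)phenyl]ethan-1-one F5. Reduce 3 (LiAlH4, THF, 0 °C) to [3-methoxy-4,5-bis(methoxymethoxy)phenyl]methanol F6 and oxidise it (MnO2, CH2Cl2) to 3-methoxy-4,5-bis(methoxymethoxy)benzaldehyde F7. Add the lithium enolate of F5 (LDA, THF, −78 °C) to F7 to give racemic 3-hydroxy-1-[3,5-dimethoxy-4-(methoxymethoxy)phenyl]-3-[3-methoxy-4,5-bis(methoxymethoxy)phenyl]propan-1-one F8. Oxidise the carbinol (Dess–Martin periodinane, NaHCO3, CH2Cl2) to 1-[3,5-dimethoxy-4-(methoxymethoxy)phenyl]-3-[3-methoxy-4,5-bis(methoxymethoxy)phenyl]propane-1,3-dione F9. Cleave the three MOM groups (3 M HCl/MeOH, 50 °C) to reach 5.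

Step 1 (bis-MOM protection). Risks: incomplete protection of the hindered 4-OH, or MOM groups that later prove awkward. The fallback switches to a hydrogenolytic protecting-group strategy with an isolated protected diketone; it sets out from 2 (and uses 1) and comes back at 5. Benzylate 2 (BnBr, K2CO3, DMF, 60 °C) to methyl 3,4-bis(benzyloxy)-5-methoxybenzoate F10. Condense F10 with 1 (LiHMDS, THF; aqueous NH4Cl work-up) to 1-[3,4-bis(benzyloxy)-5-methoxyphenyl]-3-(4-hydroxy-3,5-dimethoxyphenyl)propane-1,3-dione F11. Hydrogenolyse the benzyl ethers (H2 1 atm, Pd/C, EtOAc/MeOH, rt) to reach 5.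

**Further compounds**
F1 | step 3 | 1-(2,6-dibromo-4-hydroxy-3,5-dimethoxyphenyl)ethan-1-one | CC(=O)c1c(Br)c(OC)c(O)c(OC)c1Br
F2 | step 3 | 1-(2,6-dibromo-4-hydroxy-3,5-dimethoxyphenyl)-3-[3-methoxy-4,5-bis(methoxymethoxy)phenyl]propane-1,3-dione | COCOc1cc(C(=O)CC(=O)c2c(Br)c(OC)c(O)c(OC)c2Br)cc(OC)c1OCOC
F3 | step 3 | 5-bromo-7-hydroxy-6,8-dimethoxy-2-[3-methoxy-4,5-bis(methoxymethoxy)phenyl]-4H-chromen-4-one | COCOc1cc(-c2cc(=O)c3c(Br)c(OC)c(O)c(OC)c3o2)cc(OC)c1OCOC
F4 | step 3 | 5,7-dihydroxy-6,8-dimethoxy-2-[3-methoxy-4,5-bis(methoxymethoxy)phenyl]-4H-chromen-4-one | COCOc1cc(-c2cc(=O)c3c(O)c(OC)c(O)c(OC)c3o2)cc(OC)c1OCOC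
F5 | step 2 | 1-[3,5-dimethoxy-4-(methoxymethoxy)phenyl]ethan-1-one | CC(=O)c1cc(OC)c(OCOC)c(OC)c1
F6 | step 2 | [3-methoxy-4,5-bis(methoxymethoxy)phenyl]methanol | COCOc1cc(CO)cc(OC)c1OCOC
F7 | step 2 | 3-methoxy-4,5-bis(methoxymethoxy)benzaldehyde | COCOc1cc(C=O)cc(OC)c1OCOC
F8 | step 2 | racemic 3-hydroxy-1-[3,5-dimethoxy-4-(methoxymethoxy)phenyl]-3-[3-methoxy-4,5-bis(methoxymethoxy)phenyl]propan-1-one | COCOc1cc(C(O)CC(=O)c2cc(OC)c(OCOC)c(OC)c2)cc(OC)c1OCOC
F9 | step 2 | 1-[3,5-dimethoxy-4-(methoxymethoxy)phenyl]-3-[3-methoxy-4,5-bis(methoxymethoxy)phenyl]propane-1,3-dione | COCOc1cc(C(=O)CC(=O)c2cc(OC)c(OCOC)c(OC)c2)cc(OC)c1OCOC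
F10 | step 1 | methyl 3,4-bis(benzyloxy)-5-methoxybenzoate | COC(=O)c1cc(OC)c(OCc2ccccc2)c(OCc2ccccc2)c1
F11 | step 1 | 1-[3,4-bis(benzyloxy)-5-methoxyphenyl]-3-(4-hydroxy-3,5-dimethoxyphenyl)propane-1,3-dione | COc1cc(C(=O)CC(=O)c2cc(OC)c(O)c(OC)c2)cc(OCc2ccccc2)c1OCc1ccccc1
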